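## Retrosynthetic overview

1. Target 18 ⇐ tris(benzyl ether) 17 by global hydrogenolysis (no skeletal change).
2. 17 ⇐ acyclic α-bromo imide 12 in one radical–polar crossover: C6a–C3a bond by 5-exo closure (tetrahydrofuran ring first), then capture of the benzylic cation by the imide C=O (lactone ring second, auxiliary expelled).
3. 12 ⇐ allyl ether 10 + benzyl isoeugenol 11 (cross-metathesis); 10 ⇐ bromohydrin 8 (O-allylation).
4. 8 ⇐ bromoacetyl imide 4 + aldehyde 5 (Evans syn aldol sets C-6; C-6a, C-3a and C-3 are relayed from it in the key step); 4 ⇐ oxazolidinone 1 + bromoacetyl bromide 2.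

Assumption: target atoms are numbered as tetrahydro-1H,3H-furo[3,4-c]furan-1-one (C1 = C=O, C3 = guaiacyl carbon, C6 = catechol carbon), the bromoacetate aldol is taken to show the usual Evans syn facial bias, and catalyst-bound species (Ru carbenes, Ir photocatalyst states) are not numbered.

## Route

Step 1
Reactants: 1 (4S)-4-benzyl-1,3-oxazolidin-2-one; 2 bromoacetyl bromide
Product: 4 (4S)-4-benzyl-3-(bromoacetyl)-1,3-oxazolidin-2-one, via lithium oxazolidinide 3 (not isolated)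
Conditions: n-BuLi (1.0 equiv), THF, −78 °C; then 2 (1.1 equiv), −78 → 0 °C
Reagents that add atoms: none
Why: N-acylation of the lithiated carbamate at the acyl bromide, which is far more electrophilic than the CH2Br carbon; the stereocentre of 1 is untouched.

Step 2
Reactants: 4 (4S)-4-benzyl-3-(bromoacetyl)-1,3-oxazolidin-2-one; 5 3,4-bis(benzyloxy)benzaldehyde
Product: 8 (4S)-4-benzyl-3-[(2S,3R)-3-[3,4-bis(benzyloxy)phenyl]-2-bromo-3-hydroxypropanoyl]-1,3-oxazolidin-2-one, via dibutylboron Z-enolate 6 (not isolated), via dibutylboron aldolate 7 (not isolated)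
Conditions: n-Bu2BOTf (1.1 equiv), Et3N (1.3 equiv), CH2Cl2, −78 °C; 5, −78 → 0 °C; pH 7 buffer/MeOH/30% H2O2, 0 °C
Reagents that add atoms: none
Why: Evans syn aldol of a haloacetyl imide, in which the Z-boron enolate reacts through a Zimmerman–Traxler chair on the face opposite the benzyl group to give the (2S,3R) bromohydrin; C-3 becomes C-6 of the target (3R here and 6S there are the same geometry, only the CIP ranking changes) and C-2 is erased in step 5.

Step 3
Reactants: 8 (4S)-4-benzyl-3-[(2S,3R)-3-[3,4-bis(benzyloxy)phenyl]-2-bromo-3-hydroxypropanoyl]-1,3-oxazolidin-2-one; 9 allyl 2,2,2-trichloroacetimidate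
Product: 10 (4S)-4-benzyl-3-[(2S,3R)-3-[3,4-bis(benzyloxy)phenyl]-2-bromo-3-(prop-2-en-1-yloxy)propanoyl]-1,3-oxazolidin-2-one
Conditions: 9 (2.5 equiv), TfOH (10 mol%), CH2Cl2–cyclohexane 1:2, 0 °C → rt
Reagents that add atoms: none
Why: Acid-catalysed trichloroacetimidate O-alkylation is base-free, so neither retro-aldol nor bromohydrin-to-epoxide closure can occur, and the carbinol C–O bond is not broken, so C-3 keeps its configuration.

Step 4
Reactants: 10 (4S)-4-benzyl-3-[(2S,3R)-3-[3,4-bis(benzyloxy)phenyl]-2-bromo-3-(prop-2-en-1-yloxy)propanoyl]-1,3-oxazolidin-2-one; 11 benzyl isoeugenol, (E)-1-(benzyloxy)-2-methoxy-4-(prop-1-en-1-yl)benzene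
Product: 12 (4S)-4-benzyl-3-[(2S,3R)-3-{[(2E)-3-[4-(benzyloxy)-3-methoxyphenyl]prop-2-en-1-yl]oxy}-3-[3,4-bis(benzyloxy)phenyl]-2-bromopropanoyl]-1,3-oxazolidin-2-one
Conditions: Hoveyda–Grubbs II (5 mol%), 11 (3 equiv), CH2Cl2, 40 °C
Reagents that add atoms: none
Why: Olefin cross-metathesis of a terminal allyl ether with a propenylarene gives the conjugated E-styrenyl ether with loss of propene; no stereocentre is involved.

Step 5
Reactants: 12 (4S)-4-benzyl-3-[(2S,3R)-3-{[(2E)-3-[4-(benzyloxy)-3-methoxyphenyl]prop-2-en-1-yl]oxy}-3-[3,4-bis(benzyloxy)phenyl]-2-bromopropanoyl]-1,3-oxazolidin-2-one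
Product: 17 (3S,3aR,6S,6aS)-6-[3,4-bis(benzyloxy)phenyl]-3-[4-(benzyloxy)-3-methoxyphenyl]tetrahydro-1H,3H-furo[3,4-c]furan-1-one, via α-acyl radical 13 (not isolated), via benzylic radical 14 (not isolated), via benzylic cation 15 (not isolated), via iminium lactone 16 (not isolated)
Conditions: fac-Ir(ppy)3 (1 mol%), 2,6-lutidine (1.5 equiv), MeCN–H2O 10:1, blue LEDs, rt, degassed
Reagents that add atoms: water, O
Why: Proposed new method: excited fac-Ir(ppy)3 reduces the C–Br bond to the electrophilic α-acyl radical 13, which closes 5-exo-trig onto the electron-rich styrenyl alkene through a chair-like transition state with the C-6 aryl pseudo-equatorial and the acyl group anti to it (2,3-trans-3,4-cis tetrahydrofuran, ring 1), Ir(IV) (or Br-atom transfer and ionisation) turns benzylic radical 14 into the p-alkoxybenzyl cation 15, which the cis-placed imide C=O captures with the aryl on the convex face (ring 2), and water hydrolyses iminium 16 with loss of the auxiliary, so C-6a, C-3a and C-3 are all relayed from C-6; the closest known reaction types are the photoredox atom-transfer addition–lactonisation of α-bromo carbonyl compounds with styrenes and the stannane- or Ti(III)-mediated 5-exo cyclisation of β-(allyloxy)alkyl radicals used for furan lignans.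

Step 6
Reactants: 17 (3S,3aR,6S,6aS)-6-[3,4-bis(benzyloxy)phenyl]-3-[4-(benzyloxy)-3-methoxyphenyl]tetrahydro-1H,3H-furo[3,4-c]furan-1-one
Product: 18 (3S,3aR,6S,6aS)-6-(3,4-dihydroxyphenyl)-3-(4-hydroxy-3-methoxyphenyl)tetrahydro-1H,3H-furo[3,4-c]furan-1-one
Conditions: H2 (1 atm), 10% Pd/C, EtOAc–THF 4:1, rt, stopped at full debenzylation (about 1 h)
Reagents that add atoms: none
Why: Hydrogenolysis of the three primary ArO–CH2Ph bonds is much faster in neutral solvent than cleavage of the hindered secondary ring C–O bonds, and no stereocentre is touched.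

## Compound list

1 | (4S)-4-benzyl-1,3-oxazolidin-2-one | O=C1OC[C@H](Cc2ccccc2)N1 | starting material
2 | bromoacetyl bromide | BrCC(Br)=O | starting material
3 | lithium (4S)-4-benzyl-2-oxo-1,3-oxazolidin-3-ide | O=C1OC[C@H](Cc2ccccc2)N1[Li] | intermediate (not isolated)
4 | (4S)-4-benzyl-3-(bromoacetyl)-1,3-oxazolidin-2-one | O=C1OC[C@H](Cc2ccccc2)N1C(=O)CBr | intermediate
5 | 3,4-bis(benzyloxy)benzaldehyde | O=Cc1ccc(OCc2ccccc2)c(OCc2ccccc2)c1 | starting material
6 | (4S)-4-benzyl-3-[(Z)-2-bromo-1-(dibutylboranyloxy)ethenyl]-1,3-oxazolidin-2-one | O=C1OC[C@H](Cc2ccccc2)N1/C(OB(CCCC)CCCC)=C/Br | intermediate (not isolated)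
7 | O-dibutylboranyl aldolate of 8 | O=C1OC[C@H](Cc2ccccc2)N1C(=O)[C@@H](Br)[C@H](OB(CCCC)CCCC)c1ccc(OCc2ccccc2)c(OCc2ccccc2)c1 | intermediate (not isolated)
8 | (4S)-4-benzyl-3-[(2S,3R)-3-[3,4-bis(benzyloxy)phenyl]-2-bromo-3-hydroxypropanoyl]-1,3-oxazolidin-2-one | O=C1OC[C@H](Cc2ccccc2)N1C(=O)[C@@H](Br)[C@H](O)c1ccc(OCc2ccccc2)c(OCc2ccccc2)c1 | intermediate
9 | allyl 2,2,2-trichloroacetimidate | C=CCOC(=N)C(Cl)(Cl)Cl | starting material
10 | (4S)-4-benzyl-3-[(2S,3R)-3-[3,4-bis(benzyloxy)phenyl]-2-bromo-3-(prop-2-en-1-yloxy)propanoyl]-1,3-oxazolidin-2-one | O=C1OC[C@H](Cc2ccccc2)N1C(=O)[C@@H](Br)[C@H](OCC=C)c1ccc(OCc2ccccc2)c(OCc2ccccc2)c1 | intermediate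
11 | benzyl isoeugenol, (E)-1-(benzyloxy)-2-methoxy-4-(prop-1-en-1-yl)benzene | C/C=C/c1ccc(OCc2ccccc2)c(OC)c1 | starting material
12 | (4S)-4-benzyl-3-[(2S,3R)-3-{[(2E)-3-[4-(benzyloxy)-3-methoxyphenyl]prop-2-en-1-yl]oxy}-3-[3,4-bis(benzyloxy)phenyl]-2-bromopropanoyl]-1,3-oxazolidin-2-one | O=C1OC[C@H](Cc2ccccc2)N1C(=O)[C@@H](Br)[C@H](OC/C=C/c1ccc(OCc2ccccc2)c(OC)c1)c1ccc(OCc2ccccc2)c(OCc2ccccc2)c1 | intermediate
13 | α-acyl radical: 12 with the bromine lost and the radical at C-2 of the propanoyl chain | O=C1OC[C@H](Cc2ccccc2)N1C(=O)[CH][C@H](OC/C=C/c1ccc(OCc2ccccc2)c(OC)c1)c1ccc(OCc2ccccc2)c(OCc2ccccc2)c1 | intermediate (not isolated)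
14 | benzylic radical: 2,3-trans-3,4-cis 2-aryl-tetrahydrofuran-3-carbonyl imide with the radical on the exocyclic benzylic carbon at C-4 | O=C1OC[C@H](Cc2ccccc2)N1C(=O)[C@H]1[C@@H]([CH]c2ccc(OCc3ccccc3)c(OC)c2)CO[C@@H]1c1ccc(OCc2ccccc2)c(OCc2ccccc2)c1 | intermediate (not isolated)
15 | benzylic cation: one-electron-oxidised 14 | O=C1OC[C@H](Cc2ccccc2)N1C(=O)[C@H]1[C@@H]([CH+]c2ccc(OCc3ccccc3)c(OC)c2)CO[C@@H]1c1ccc(OCc2ccccc2)c(OCc2ccccc2)c1 | intermediate (not isolated)
16 | iminium lactone bromide: bicyclic O-alkylated imide, C1 of the furofuranone doubly bonded to the oxazolidinone nitrogen | COc1cc([C@H]2OC(=[N+]4C(=O)OC[C@@H]4Cc4ccccc4)[C@H]3[C@@H]2CO[C@@H]3c2ccc(OCc4ccccc4)c(OCc4ccccc4)c2)ccc1OCc1ccccc1.[Br-] | intermediate (not isolated)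
17 | (3S,3aR,6S,6aS)-6-[3,4-bis(benzyloxy)phenyl]-3-[4-(benzyloxy)-3-methoxyphenyl]tetrahydro-1H,3H-furo[3,4-c]furan-1-one | COc1cc([C@H]2OC(=O)[C@H]3[C@@H]2CO[C@@H]3c2ccc(OCc4ccccc4)c(OCc4ccccc4)c2)ccc1OCc1ccccc1 | intermediate
18 | (3S,3aR,6S,6aS)-6-(3,4-dihydroxyphenyl)-3-(4-hydroxy-3-methoxyphenyl)tetrahydro-1H,3H-furo[3,4-c]furan-1-one | COc1cc([C@H]2OC(=O)[C@H]3[C@@H]2CO[C@@H]3c2ccc(O)c(O)c2)ccc1O | target

## Step count and risks

Total step count: 6. Longest linear sequence: 6 (1 → 4 → 8 → 10 → 12 → 17 → 18).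

The bicyclisation (step 5) is the least certain step. The 3,4-cis preference of the radical closure is precedented only for ester- and Ti-alkoxide-bearing radicals, only the cis radical can lactonise, and oxidation of 14 may be slower than hydrogen-atom capture. E/Z isomerisation of the styrene by the photocatalyst is harmless, since the alkene geometry is lost at 14. The fallback sets out from 12 and comes back at 17, closing the rings in two operations by inner-sphere halogen transfer instead of photoredox crossover. CuBr/tris(2-pyridylmethyl)amine (10 mol%) in MeCN at 60 °C gives the atom-transfer cyclisation product, the benzylic bromide (4S)-4-benzyl-3-{[2,3-trans-3,4-cis-2-[3,4-bis(benzyloxy)phenyl]-4-{[4-(benzyloxy)-3-methoxyphenyl]bromomethyl}oxolan-3-yl]carbonyl}-1,3-oxazolidin-2-one F1. F1 is then ionised with AgOTf and 2,6-lutidine in wet acetone at 0 °C, so that the imide carbonyl closes the lactone and releases the auxiliary to give 17.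

The O-allylation (step 3) may stall on the hindered secondary alcohol, and prolonged exposure to TfOH could ionise the electron-rich benzylic C-3 and erode the enantiomeric purity. The fallback sets out from 8 and comes back at 12, skipping 10 and the metathesis, by using a far more reactive cation donor at low temperature. 4-(Benzyloxy)-3-methoxybenzaldehyde and vinylmagnesium bromide give racemic 1-[4-(benzyloxy)-3-methoxyphenyl]prop-2-en-1-ol F2, and Cl3CCN with catalytic DBU gives 1-[4-(benzyloxy)-3-methoxyphenyl]prop-2-en-1-yl 2,2,2-trichloroacetimidate F3. F3 with 8 and TMSOTf (5 mol%) in CH2Cl2 at −40 °C ionises to the p-alkoxycinnamyl cation, which 8 captures at the terminal carbon to give the E-ether 12 directly.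

The final hydrogenolysis (step 6) can over-reduce: the benzylic lactone C3–O and the benzylic ether C6–O bonds of 17 are themselves hydrogenolysable, as in the known Pd/C conversion of pinoresinol to lariciresinol. The fallback sets out from 4 and comes back at 18, carrying the phenols as acetates so that no reductive step is needed. The aldol of 4 with commercial 3,4-diacetoxybenzaldehyde (same boron conditions, non-oxidative work-up) gives (4S)-4-benzyl-3-[(2S,3R)-2-bromo-3-(3,4-diacetoxyphenyl)-3-hydroxypropanoyl]-1,3-oxazolidin-2-one F4. Allylation with 9 gives its O-allyl ether F5, and cross-metathesis with commercial isoeugenyl acetate gives (4S)-3-[(2S,3R)-3-{[(2E)-3-(4-acetoxy-3-methoxyphenyl)prop-2-en-1-yl]oxy}-2-bromo-3-(3,4-diacetoxyphenyl)propanoyl]-4-benzyl-1,3-oxazolidin-2-one F6. The same light-driven bicyclisation (or the Cu/Ag variant, since the acetoxy-substituted cation is less stabilised) gives (3S,3aR,6S,6aS)-3-(4-acetoxy-3-methoxyphenyl)-6-(3,4-diacetoxyphenyl)tetrahydro-1H,3H-furo[3,4-c]furan-1-one F7. NH3 in MeOH at 0 °C then cleaves the three aryl acetates to give 18.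

## Further compounds

F1 | step 5 | (4S)-4-benzyl-3-{[2,3-trans-3,4-cis-2-[3,4-bis(benzyloxy)phenyl]-4-{[4-(benzyloxy)-3-methoxyphenyl]bromomethyl}oxolan-3-yl]carbonyl}-1,3-oxazolidin-2-one (bromide epimers) | O=C1OC[C@H](Cc2ccccc2)N1C(=O)[C@H]1[C@@H](C(Br)c2ccc(OCc3ccccc3)c(OC)c2)CO[C@@H]1c1ccc(OCc2ccccc2)c(OCc2ccccc2)c1
F2 | step 3 | 1-[4-(benzyloxy)-3-methoxyphenyl]prop-2-en-1-ol (racemic) | C=CC(O)c1ccc(OCc2ccccc2)c(OC)c1
F3 | step 3 | 1-[4-(benzyloxy)-3-methoxyphenyl]prop-2-en-1-yl 2,2,2-trichloroacetimidate (racemic) | C=CC(OC(=N)C(Cl)(Cl)Cl)c1ccc(OCc2ccccc2)c(OC)c1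
F4 | step 6 | (4S)-4-benzyl-3-[(2S,3R)-2-bromo-3-(3,4-diacetoxyphenyl)-3-hydroxypropanoyl]-1,3-oxazolidin-2-one | O=C1OC[C@H](Cc2ccccc2)N1C(=O)[C@@H](Br)[C@H](O)c1ccc(OC(C)=O)c(OC(C)=O)c1
F5 | step 6 | (4S)-4-benzyl-3-[(2S,3R)-2-bromo-3-(3,4-diacetoxyphenyl)-3-(prop-2-en-1-yloxy)propanoyl]-1,3-oxazolidin-2-one | O=C1OC[C@H](Cc2ccccc2)N1C(=O)[C@@H](Br)[C@H](OCC=C)c1ccc(OC(C)=O)c(OC(C)=O)c1
F6 | step 6 | (4S)-3-[(2S,3R)-3-{[(2E)-3-(4-acetoxy-3-methoxyphenyl)prop-2-en-1-yl]oxy}-2-bromo-3-(3,4-diacetoxyphenyl)propanoyl]-4-benzyl-1,3-oxazolidin-2-one | O=C1OC[C@H](Cc2ccccc2)N1C(=O)[C@@H](Br)[C@H](OC/C=C/c1ccc(OC(C)=O)c(OC)c1)c1ccc(OC(C)=O)c(OC(C)=O)c1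
F7 | step 6 | (3S,3aR,6S,6aS)-3-(4-acetoxy-3-methoxyphenyl)-6-(3,4-diacetoxyphenyl)tetrahydro-1H,3H-furo[3,4-c]furan-1-one | COc1cc([C@H]2OC(=O)[C@H]3[C@@H]2CO[C@@H]3c2ccc(OC(C)=O)c(OC(C)=O)c2)ccc1OC(C)=O
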